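**Retrosynthetic overview**
1. The target is a germacranolide (ten-membered ring C1–C10, butenolide O–C6/C7=C11/C12, C13 = CH2OAc). The last operations are the 4,5-epoxide (directed by 1-OH), the C1 carbinol (ketone reduction) and the C8 methacrylate.
2. Key disconnection: the lactone C6–O bond, formed in the same operation that cleaves a temporary C1–C6 bond. Keto butenolide 28 comes from the cadinane-type decalin 24 (angular C1–OH, tert-butyl alkylidene ester) by alkoxyl-radical ring expansion and oxidative lactonisation.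
3. Enabling feature: the oxygens on C1 and C6 sit 1,6 across the ten-membered ring, and C6 lies between the (Z)-C4=C5 olefin and the C7=C11 acrylate. A C1–C6 bond therefore turns the ring into two six-membered rings (ring A = C1–C6 cyclohexene, which fixes the Z olefin; ring B = C6–C10, C1), and breaking that bond from the C1 alkoxyl radical leaves a doubly stabilised C6 radical next to the carboxyl group.
4. Decalin 24 comes from the intramolecular Diels–Alder reaction of trienoate silyl enol ether 21 (rings A and B together). 21 comes from enol triflate 15 and dienyl boronate 18 (Suzuki), 15 from aldehyde 8 and ester 10 (aldol), and 8 from (S)-5-(hydroxymethyl)butyrolactone 1, which supplies C8 and, by trans-methylation, C10.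
5. Ring order: rings A and B of the decalin (step 15), then the ten-membered carbocycle and the butenolide together (step 18), then the epoxide (step 22).

Key step: step 18

Remark (structure and notation): read from the SMILES, the 4,5-epoxide is cis (C3 and C6 on the same side, i.e. derived from a 4Z olefin) and 1-OH, the epoxide oxygen, 6-O, 8-O and 10-Me lie on one face of the ring; germacrane numbering (C14 on C10, C15 on C4) is used for all intermediates; TBS = tert-butyldimethylsilyl, TMS = trimethylsilyl, Tr = trityl.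

**Route**

Step 1
Reactants: 1 (S)-5-(hydroxymethyl)dihydrofuran-2(3H)-one
Product: 2 (S)-5-(trityloxymethyl)dihydrofuran-2(3H)-one
Conditions: TrCl, Et3N, DMAP (cat.), CH2Cl2, rt
Reagents that add atoms: trityl chloride, ClC(c1ccccc1)(c1ccccc1)c1ccccc1
Why: Tritylation of the primary alcohol installs the bulky group that shields one face of the lactone in the next step.

Step 2
Reactants: 2 (S)-5-(trityloxymethyl)dihydrofuran-2(3H)-one
Product: 4 (3R,5S)-3-methyl-5-(trityloxymethyl)dihydrofuran-2(3H)-one, via lithium enolate 3 (not isolated)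
Conditions: LiN(i-Pr)2, THF, −78 °C; MeI, −78 °C
Reagents that add atoms: iodomethane, CI
Why: Enolate alkylation in which iodomethane attacks the face anti to the trityloxymethyl group, which should give the 3,5-trans lactone and so set C10 (R) relative to C8 (S).

Step 3
Reactants: 4 (3R,5S)-3-methyl-5-(trityloxymethyl)dihydrofuran-2(3H)-one
Product: 5 (2R,4S)-4-hydroxy-N-methoxy-N,2-dimethyl-5-(trityloxy)pentanamide
Conditions: MeNH(OMe)·HCl, AlMe3, CH2Cl2, 0 °C → rt
Reagents that add atoms: N,O-dimethylhydroxylamine hydrochloride, CNOC.Cl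
Why: Aluminium-amide aminolysis of the lactone (Weinreb amide formation) opens the ring without touching C8 or C10 and keeps C1 as an acyl group that tolerates the bases used later.

Step 4
Reactants: 5 (2R,4S)-4-hydroxy-N-methoxy-N,2-dimethyl-5-(trityloxy)pentanamide
Product: 6 (2R,4S)-4-(TBS-oxy)-N-methoxy-N,2-dimethyl-5-(trityloxy)pentanamide
Conditions: TBSCl, imidazole, DMF, rt
Reagents that add atoms: tert-butyldimethylsilyl chloride, CC(C)(C)[Si](C)(C)Cl
Why: Silylation of the secondary C8 hydroxyl, done promptly, prevents relactonisation and gives the C8 protecting group that is carried through the key step.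

Step 5
Reactants: 6 (2R,4S)-4-(TBS-oxy)-N-methoxy-N,2-dimethyl-5-(trityloxy)pentanamide
Product: 7 (2R,4S)-4-(TBS-oxy)-5-hydroxy-N-methoxy-N,2-dimethylpentanamide
Conditions: ZnBr2, CH2Cl2/MeOH, rt
Reagents that add atoms: none
Why: Lewis-acid detritylation with methanol as trityl-cation trap should leave the secondary TBS ether and the Weinreb amide intact.

Step 6
Reactants: 7 (2R,4S)-4-(TBS-oxy)-5-hydroxy-N-methoxy-N,2-dimethylpentanamide
Product: 8 (2R,4S)-4-(TBS-oxy)-N-methoxy-N,2-dimethyl-5-oxopentanamide
Conditions: Dess–Martin periodinane, pyridine, CH2Cl2, 0 °C → rt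
Reagents that add atoms: none
Why: Buffered Dess–Martin oxidation gives the α-silyloxy aldehyde (C7) without epimerising C8; it is used at once.

Step 7
Reactants: 9 tert-butyl 3-hydroxypropanoate
Product: 10 tert-butyl 3-(TBS-oxy)propanoate
Conditions: TBSCl, imidazole, CH2Cl2, rt
Reagents that add atoms: tert-butyldimethylsilyl chloride, CC(C)(C)[Si](C)(C)Cl
Why: Standard silylation provides the C11–C13 unit with O13 already in place and masked by a poor leaving group.

Step 8
Reactants: 8 (2R,4S)-4-(TBS-oxy)-N-methoxy-N,2-dimethyl-5-oxopentanamide; 10 tert-butyl 3-(TBS-oxy)propanoate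
Product: 12 tert-butyl (4S,6R)-4-(TBS-oxy)-2-[(TBS-oxy)methyl]-3-hydroxy-7-[methoxy(methyl)amino]-6-methyl-7-oxoheptanoate (C2/C3 diastereomer mixture), via lithium enolate 11 (not isolated)
Conditions: LiN(i-Pr)2, THF, −78 °C (10); then 8, −78 °C; aq NH4Cl
Reagents that add atoms: none
Why: Aldol addition of the ester enolate to the aldehyde forms C7–C11; at −78 °C the enolate should add faster than it loses silanolate, the Weinreb amide is inert, and the two new centres are removed in steps 9 and 10.

Step 9
Reactants: 12 the aldol adduct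
Product: 13 tert-butyl (4S,6R)-4-(TBS-oxy)-2-[(TBS-oxy)methyl]-7-[methoxy(methyl)amino]-6-methyl-3,7-dioxoheptanoate (C2 epimers)
Conditions: Dess–Martin periodinane, pyridine, CH2Cl2, rt
Reagents that add atoms: none
Why: Dess–Martin oxidation of the β-hydroxy ester gives the β-keto ester (C7 ketone) under non-basic conditions that should avoid β-elimination of the silyloxy group.

Step 10
Reactants: 13 the β-keto ester
Product: 15 tert-butyl (2Z,4S,6R)-4-(TBS-oxy)-2-[(TBS-oxy)methyl]-7-[methoxy(methyl)amino]-6-methyl-7-oxo-3-(trifluoromethylsulfonyloxy)hept-2-enoate, via lithium chelate enolate 14 (not isolated)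
Conditions: LiN(SiMe3)2, THF, −78 °C; N-(5-chloro-2-pyridyl)bis(trifluoromethanesulfonimide), −78 → 0 °C
Reagents that add atoms: N-(5-chloro-2-pyridyl)bis(trifluoromethanesulfonimide), O=S(=O)(N(c1ccc(Cl)cn1)S(=O)(=O)C(F)(F)F)C(F)(F)F
Why: Enol triflate formation from a β-keto ester; the lithium enolate is a chelate with the enolate oxygen cis to the ester carbonyl, so O-sulfonylation should give the triflate cis to CO2t-Bu (2Z).

Step 11
Reactants: 16 2-methylbut-1-en-3-yne; 17 pinacolborane
Product: 18 (E)-4,4,5,5-tetramethyl-2-(3-methylbuta-1,3-dienyl)-1,3,2-dioxaborolane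
Conditions: Cp2Zr(H)Cl (5 mol %), Et3N (10 mol %), neat, 60 °C
Reagents that add atoms: none
Why: Zirconium-catalysed syn hydroboration of the terminal alkyne gives the (E)-dienyl boronate that carries C3–C6 and C15.

Step 12
Reactants: 15 the (2Z)-enol triflate; 18 the (E)-dienyl boronate
Product: 19 tert-butyl (2E,4S,6R)-4-(TBS-oxy)-2-[(TBS-oxy)methyl]-7-[methoxy(methyl)amino]-6-methyl-3-[(E)-3-methylbuta-1,3-dienyl]-7-oxohept-2-enoate
Conditions: Pd(PPh3)4 (5 mol %), K3PO4, THF/H2O, 50 °C
Reagents that add atoms: none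
Why: Suzuki–Miyaura coupling with retention at both sp2 carbons places the dienyl group (C6) cis to the ester on the tetrasubstituted C7=C11 olefin, the geometry needed later for lactonisation onto C6.

Step 13
Reactants: 19 the trienoate Weinreb amide
Product: 20 tert-butyl (2E,4S,6R)-4-(TBS-oxy)-2-[(TBS-oxy)methyl]-6-methyl-3-[(E)-3-methylbuta-1,3-dienyl]-7-oxooct-2-enoate
Conditions: MeMgBr, THF, −20 → 0 °C; aq NH4Cl
Reagents that add atoms: methylmagnesium bromide, C[Mg]Br
Why: Weinreb ketone synthesis; the chelated tetrahedral intermediate prevents over-addition, the hindered fully substituted tert-butyl enoate should not react, and the C1 ketone appears only now so that C10 has not met base as an α-keto centre.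

Step 14
Reactants: 20 the trienoate methyl ketone
Product: 21 tert-butyl (2E,4S,6R)-4-(TBS-oxy)-2-[(TBS-oxy)methyl]-6-methyl-3-[(E)-3-methylbuta-1,3-dienyl]-7-(trimethylsilyloxy)octa-2,7-dienoate
Conditions: TMSOTf, Et3N, CH2Cl2, −78 °C
Reagents that add atoms: trimethylsilyl triflate, C[Si](C)(C)OS(=O)(=O)C(F)(F)F
Why: Soft enolisation removes the unhindered methyl proton rather than the C10 methine, which should give the terminal silyl enol ether (C1=C2) without epimerising C10.

Step 15
Reactants: 21 the trienoate silyl enol ether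
Product: 22 tert-butyl (E)-3-(TBS-oxy)-2-[(2S,4R)-2-(TBS-oxy)-4,7-dimethyl-4a-(trimethylsilyloxy)-3,4,4a,5,6,8a-hexahydronaphthalen-1(2H)-ylidene]propanoate (mixture of C1/C6 ring-fusion isomers)
Conditions: PhMe (5 mM), BHT, Et3N (trace), 150 °C, sealed tube
Reagents that add atoms: none
Why: Inverse-electron-demand intramolecular Diels–Alder reaction of a 1,3,9-decatriene: the nucleophilic enol-ether carbon C2 bonds to the electrophilic trienoate terminus C3 and C1 to C6, the tether fixes the regiochemistry, and ring A carries C4=C5 necessarily as a cis olefin; the new centres C1 and C6 are not controlled and both are erased in step 18.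

Step 16
Reactants: 22 the decalin silyl ether
Product: 23 tert-butyl (E)-3-hydroxy-2-[(2S,4R)-2-(TBS-oxy)-4a-hydroxy-4,7-dimethyl-3,4,4a,5,6,8a-hexahydronaphthalen-1(2H)-ylidene]propanoate
Conditions: CSA (cat.), MeOH/CH2Cl2, 0 °C
Reagents that add atoms: none
Why: Acid methanolysis removes the labile tertiary TMS ether and the primary allylic TBS ether, while the hindered secondary C8 TBS ether and the tert-butyl ester should survive.

Step 17
Reactants: 23 the diol
Product: 24 tert-butyl (E)-3-acetoxy-2-[(2S,4R)-2-(TBS-oxy)-4a-hydroxy-4,7-dimethyl-3,4,4a,5,6,8a-hexahydronaphthalen-1(2H)-ylidene]propanoate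
Conditions: Ac2O, pyridine, DMAP (cat.), CH2Cl2, 0 °C
Reagents that add atoms: acetic anhydride, CC(=O)OC(C)=O
Why: Acylation of the primary C13 alcohol; the angular tertiary C1 alcohol should not be acetylated under these conditions.

Step 18
Reactants: 24 the angular decalinol with the C13 acetate and tert-butyl ester
Product: 28 (6R,8S,10R)-13-acetoxy-8-(TBS-oxy)-1-oxogermacra-4Z,7(11)-dien-12,6-olide, via alkoxyl radical 25 (not isolated), via allyl radical 26 (not isolated), via tert-butyl lactonium ion 27 (not isolated)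
Conditions: Pb(OAc)4, Cu(OAc)2 (10 mol %), pyridine, PhH, 60 °C
Reagents that add atoms: none
Why: Proposed new method: the tertiary C1–OH exchanges onto tetravalent lead and homolysis gives alkoxyl radical 25; β-scission of the C1–C6 ring-fusion bond, the only scission that leaves a stabilised radical (allylic to C4=C5 and conjugated with C7=C11–CO2t-Bu), turns the decalin into the ten-membered C1 ketone 26, which Pb(OAc)4 or divalent copper oxidises to the allyl cation; the carbonyl oxygen of the tert-butyl ester, held cis to C6 on C7=C11, adds to C6 to give lactonium ion 27, and loss of isobutene gives 28. The closest known reaction types are the Pb(OAc)4 and hypoiodite β-fragmentations of angular decalinols and 5-hydroxy steroids to cyclodecenones and the Kharasch–Sosnovsky oxidative C–O coupling of allyl radicals; their merger with an ester-terminated lactonisation is untested. The carbocycle arises by ring expansion (two fused six-membered rings to one ten-membered ring, no ring closure) and the butenolide by 5-exo attack of oxygen on the C6 terminus of the C4–C5–C6 allyl cation, which forms the C6–O bond. C6 is the only new stereocentre and is set under control of C8: A(1,3) strain with C13H2OAc keeps H8 in the plane of C7=C11 with OTBS and C9 on opposite faces, and in the sickle-shaped cation (C7 anti to C4) the C9–C10–C1–C2 tether is expected to pass beneath H6, so that oxygen adds to the free face and gives the 6,8-cis lactone (6R in 28, the same spatial sense as 6S in the target); this facial preference is the least secure element of the step. The step needs regioselective scission (secured by the doubly activated C6), capture at C6 rather than C4 (five- versus seven-membered ring) and retention of the 4Z olefin (secured by the rotation barrier of the allyl system and the short lifetime of 26 in the presence of Cu(OAc)2).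

Step 19
Reactants: 28 the C8 silyl ether keto lactone
Product: 29 (6R,8S,10R)-13-acetoxy-8-hydroxy-1-oxogermacra-4Z,7(11)-dien-12,6-olide
Conditions: HF·pyridine, THF, 0 °C → rt
Reagents that add atoms: none
Why: Acidic fluoride desilylation avoids base, so the epimerisable C6 (γ-position of the butenolide) and C10 (α to the ketone) and the acetate should be untouched.

Step 20
Reactants: 29 the C8 alcohol
Product: 30 (6R,8S,10R)-13-acetoxy-8-(methacryloyloxy)-1-oxogermacra-4Z,7(11)-dien-12,6-olide
Conditions: methacrylic anhydride, Et3N, DMAP (cat.), BHT, CH2Cl2, 0 °C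
Reagents that add atoms: methacrylic anhydride, C=C(C)C(=O)OC(=O)C(C)=C
Why: DMAP-catalysed acylation of the only free hydroxyl installs the methacrylate with retention at C8.

Step 21
Reactants: 30 the keto methacrylate
Product: 31 (1S,6R,8S,10R)-13-acetoxy-1-hydroxy-8-(methacryloyloxy)germacra-4Z,7(11)-dien-12,6-olide
Conditions: LiAlH(Ot-Bu)3, THF, −78 → −30 °C
Reagents that add atoms: none
Why: Chemoselective ketone reduction by a bulky hydride that leaves esters, the lactone and the acrylate alone; steric approach control (peripheral attack anti to the adjacent C10 methyl, as in reductions of 2-methylcycloalkanones) should give the 1,10-cis alcohol (1S).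

Step 22
Reactants: 31 the C1 alcohol
Product: 32 (1S,4R,5S,6S,8S,10R)-13-acetoxy-4,5-epoxy-1-hydroxy-8-(methacryloyloxy)germacr-7(11)-en-12,6-olide (CNP0119405.1)
Conditions: VO(acac)2 (5 mol %), t-BuOOH, CH2Cl2, 0 °C → rt
Reagents that add atoms: tert-butyl hydroperoxide, CC(C)(C)OO
Why: Hydroxyl-directed vanadium-catalysed epoxidation: the bishomoallylic C1–OH binds vanadium and delivers oxygen across the ring to the syn face of the (4Z)-olefin, which should give the cis-epoxide on the face of 1-OH (4R,5S); the electron-poor methacrylate and butenolide olefins do not react.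

**Compound list**
1 | (S)-5-(hydroxymethyl)dihydrofuran-2(3H)-one | O=C1CC[C@@H](CO)O1 | starting material
2 | (S)-5-(trityloxymethyl)dihydrofuran-2(3H)-one | O=C1CC[C@@H](COC(c2ccccc2)(c2ccccc2)c2ccccc2)O1 | intermediate
3 | lithium enolate of 2 (not isolated) | [Li+].[O-]C1=CC[C@@H](COC(c2ccccc2)(c2ccccc2)c2ccccc2)O1 | intermediate
4 | (3R,5S)-3-methyl-5-(trityloxymethyl)dihydrofuran-2(3H)-one | O=C1[C@H](C)C[C@@H](COC(c2ccccc2)(c2ccccc2)c2ccccc2)O1 | intermediate
5 | (2R,4S)-4-hydroxy-N-methoxy-N,2-dimethyl-5-(trityloxy)pentanamide | O[C@H](COC(c1ccccc1)(c1ccccc1)c1ccccc1)C[C@@H](C)C(=O)N(C)OC | intermediate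
6 | (2R,4S)-4-(TBS-oxy)-N-methoxy-N,2-dimethyl-5-(trityloxy)pentanamide | CC(C)(C)[Si](C)(C)O[C@H](COC(c1ccccc1)(c1ccccc1)c1ccccc1)C[C@@H](C)C(=O)N(C)OC | intermediate
7 | (2R,4S)-4-(TBS-oxy)-5-hydroxy-N-methoxy-N,2-dimethylpentanamide | CC(C)(C)[Si](C)(C)O[C@H](CO)C[C@@H](C)C(=O)N(C)OC | intermediate
8 | (2R,4S)-4-(TBS-oxy)-N-methoxy-N,2-dimethyl-5-oxopentanamide | CC(C)(C)[Si](C)(C)O[C@H](C=O)C[C@@H](C)C(=O)N(C)OC | intermediate
9 | tert-butyl 3-hydroxypropanoate | CC(C)(C)OC(=O)CCO | starting material
10 | tert-butyl 3-(TBS-oxy)propanoate | CC(C)(C)OC(=O)CCO[Si](C)(C)C(C)(C)C | intermediate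
11 | lithium enolate of 10 (not isolated) | [Li+].[O-]C(OC(C)(C)C)=CCO[Si](C)(C)C(C)(C)C | intermediate
12 | aldol adduct, tert-butyl (4S,6R)-4-(TBS-oxy)-2-[(TBS-oxy)methyl]-3-hydroxy-7-[methoxy(methyl)amino]-6-methyl-7-oxoheptanoate (C2/C3 mixture) | CC(C)(C)[Si](C)(C)O[C@H](C(O)C(CO[Si](C)(C)C(C)(C)C)C(=O)OC(C)(C)C)C[C@@H](C)C(=O)N(C)OC | intermediate
13 | β-keto ester, tert-butyl (4S,6R)-4-(TBS-oxy)-2-[(TBS-oxy)methyl]-7-[methoxy(methyl)amino]-6-methyl-3,7-dioxoheptanoate (C2 epimers) | CC(C)(C)[Si](C)(C)O[C@H](C(=O)C(CO[Si](C)(C)C(C)(C)C)C(=O)OC(C)(C)C)C[C@@H](C)C(=O)N(C)OC | intermediate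
14 | lithium chelate enolate of 13, enolate oxygen cis to the ester (not isolated) | [Li+].CC(C)(C)[Si](C)(C)O[C@H](/C([O-])=C(\CO[Si](C)(C)C(C)(C)C)C(=O)OC(C)(C)C)C[C@@H](C)C(=O)N(C)OC | intermediate
15 | (2Z)-enol triflate, tert-butyl (2Z,4S,6R)-4-(TBS-oxy)-2-[(TBS-oxy)methyl]-7-[methoxy(methyl)amino]-6-methyl-7-oxo-3-(trifluoromethylsulfonyloxy)hept-2-enoate | CC(C)(C)[Si](C)(C)O[C@H](/C(OS(=O)(=O)C(F)(F)F)=C(\CO[Si](C)(C)C(C)(C)C)C(=O)OC(C)(C)C)C[C@@H](C)C(=O)N(C)OC | intermediate
16 | 2-methylbut-1-en-3-yne | C#CC(C)=C | starting material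
17 | pinacolborane (4,4,5,5-tetramethyl-1,3,2-dioxaborolane) | CC1(C)OBOC1(C)C | starting material
18 | (E)-4,4,5,5-tetramethyl-2-(3-methylbuta-1,3-dienyl)-1,3,2-dioxaborolane | CC(=C)/C=C/B1OC(C)(C)C(C)(C)O1 | intermediate
19 | trienoate Weinreb amide (dienyl cis to CO2t-Bu; C8 S, C10 R) | CC(C)(C)[Si](C)(C)O[C@H](/C(/C=C/C(C)=C)=C(\CO[Si](C)(C)C(C)(C)C)C(=O)OC(C)(C)C)C[C@@H](C)C(=O)N(C)OC | intermediate
20 | trienoate methyl ketone | CC(C)(C)[Si](C)(C)O[C@H](/C(/C=C/C(C)=C)=C(\CO[Si](C)(C)C(C)(C)C)C(=O)OC(C)(C)C)C[C@@H](C)C(C)=O | intermediate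
21 | trienoate trimethylsilyl enol ether | CC(C)(C)[Si](C)(C)O[C@H](/C(/C=C/C(C)=C)=C(\CO[Si](C)(C)C(C)(C)C)C(=O)OC(C)(C)C)C[C@@H](C)C(=C)O[Si](C)(C)C | intermediate
22 | decalin with C1–OTMS, C8–OTBS, C13–OTBS, C4=C5 and exocyclic C7=C11 (CO2t-Bu cis to C6); C1/C6 isomer mixture | CC(C)(C)[Si](C)(C)O[C@H]1C[C@@H](C)C2(O[Si](C)(C)C)CCC(C)=CC2/C1=C(/CO[Si](C)(C)C(C)(C)C)C(=O)OC(C)(C)C | intermediate
23 | decalin diol (C1–OH, C13–OH, C8–OTBS) | CC(C)(C)[Si](C)(C)O[C@H]1C[C@@H](C)C2(O)CCC(C)=CC2/C1=C(/CO)C(=O)OC(C)(C)C | intermediate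
24 | decalinol acetate (C1–OH, C13–OAc, C8–OTBS), key-step substrate | CC(C)(C)[Si](C)(C)O[C@H]1C[C@@H](C)C2(O)CCC(C)=CC2/C1=C(/COC(C)=O)C(=O)OC(C)(C)C | intermediate
25 | C1 alkoxyl radical of 24 (not isolated) | CC(C)(C)[Si](C)(C)O[C@H]1C[C@@H](C)C2([O])CCC(C)=CC2/C1=C(/COC(C)=O)C(=O)OC(C)(C)C | intermediate
26 | ring-expanded C6 allyl radical, ten-membered C1 ketone (not isolated) | CC(C)(C)[Si](C)(C)O[C@H]1C[C@@H](C)C(=O)CC/C(C)=C\[CH]/C1=C(/COC(C)=O)C(=O)OC(C)(C)C | intermediate
27 | O-tert-butyl lactonium ion (not isolated) | CC(C)(C)[Si](C)(C)O[C@H]1C[C@@H](C)C(=O)CC/C(C)=C\[C@H]2OC(=[O+]C(C)(C)C)C(COC(C)=O)=C12 | intermediate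
28 | (6R,8S,10R)-13-acetoxy-8-(TBS-oxy)-1-oxogermacra-4Z,7(11)-dien-12,6-olide | CC(C)(C)[Si](C)(C)O[C@H]1C[C@@H](C)C(=O)CC/C(C)=C\[C@H]2OC(=O)C(COC(C)=O)=C12 | intermediate
29 | (6R,8S,10R)-13-acetoxy-8-hydroxy-1-oxogermacra-4Z,7(11)-dien-12,6-olide | O[C@H]1C[C@@H](C)C(=O)CC/C(C)=C\[C@H]2OC(=O)C(COC(C)=O)=C12 | intermediate
30 | (6R,8S,10R)-13-acetoxy-8-(methacryloyloxy)-1-oxogermacra-4Z,7(11)-dien-12,6-olide | C=C(C)C(=O)O[C@H]1C[C@@H](C)C(=O)CC/C(C)=C\[C@H]2OC(=O)C(COC(C)=O)=C12 | intermediate
31 | (1S,6R,8S,10R)-13-acetoxy-1-hydroxy-8-(methacryloyloxy)germacra-4Z,7(11)-dien-12,6-olide | C=C(C)C(=O)O[C@H]1C[C@@H](C)[C@@H](O)CC/C(C)=C\[C@H]2OC(=O)C(COC(C)=O)=C12 | intermediate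
32 | CNP0119405.1, (1S,4R,5S,6S,8S,10R)-13-acetoxy-4,5-epoxy-1-hydroxy-8-(methacryloyloxy)germacr-7(11)-en-12,6-olide | C=C(C)C(=O)O[C@H]1C[C@@H](C)[C@@H](O)CC[C@@]2(C)O[C@H]2[C@H]2OC(=O)C(COC(C)=O)=C12 | target

**Step count**
Total: 22 steps. Longest linear sequence: 20 steps (steps 1–6, 8–10, 12–22).

**Steps most likely to fail**

Step 18 (Proposed new method). After β-scission the allyl radical or cation may lose a proton to a triene or be captured by acetate instead of by the ester carbonyl, the C4=C5 olefin may lose its Z geometry, or oxygen may add to the wrong face of C6. The fallback separates the events into two known reactions and sets out from 24. Hypoiodite fragmentation (PhI(OAc)2, I2, visible light, cyclohexane/CH2Cl2) cleaves the same C1–C6 bond and caps the carbon radical by iodine-atom transfer, with no oxidation to a cation, to give the ring-expanded allylic iodide F1 (C6 epimers; any C4 regioisomer converges on ionisation). Silver-assisted ionisation (AgOTf, 2,6-di-tert-butylpyridine, CH2Cl2, −20 °C) then lets the tert-butyl ester close the butenolide with loss of isobutene, and the route is rejoined at 28.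

Step 15. The silyl enol ether may engage the diene too slowly, so that desilylation or polymerisation of the trienoate wins at the temperature needed. The fallback builds the same decalin without a cycloaddition and sets out from enol triflate 15. Stille coupling with allyltributylstannane (Pd(PPh3)4, LiCl, THF, 65 °C) gives the allyl-substituted enoate F2. Addition of 3-methylbut-3-enylmagnesium bromide to the Weinreb amide gives the ketone F3. LiN(SiMe3)2 (THF, −78 → −40 °C) generates the extended ester enolate, whose γ-carbon C6 adds to the C1 ketone (intramolecular vinylogous aldol, six-membered ring B) to give the hydroxy diene F4. Ring-closing metathesis with the second-generation Grubbs catalyst (H2IMes)(PCy3)Cl2Ru=CHPh (CH2Cl2, 40 °C) joins the C6 vinyl and C4 isopropenyl groups to ring A and gives the decalinol F5, the cis olefin being fixed by the ring. The conditions of step 16 (CSA, MeOH) remove the primary silyl ether and the route is rejoined at 23.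

Step 22. Direction by the bishomoallylic hydroxyl across the medium ring may be weak, leading to slow oxidation and poor facial selectivity, or the Lewis-acidic vanadium may promote opening of the new epoxide. The fallback replaces substrate direction by reagent control and sets out from 31. Shi epoxidation (fructose-derived ketone of the enantiomeric series matched to the required face, Oxone, buffered MeCN/dimethoxymethane/H2O, 0 °C) oxidises only the electron-rich trisubstituted olefin and returns directly to 32 without any new intermediate.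

**Further compounds**
F1 | step 18 | ring-expanded allylic iodide, (8S,10R)-13-acetoxy-8-(TBS-oxy)-6-iodo-1-oxogermacra-4Z,7(11)-dien-12-oic acid tert-butyl ester (C6 epimers) | CC(C)(C)[Si](C)(C)O[C@H]1C[C@@H](C)C(=O)CC/C(C)=C\C(I)/C1=C(/COC(C)=O)C(=O)OC(C)(C)C
F2 | step 15 | allyl-substituted enoate Weinreb amide (allyl cis to CO2t-Bu) | CC(C)(C)[Si](C)(C)O[C@H](/C(CC=C)=C(\CO[Si](C)(C)C(C)(C)C)C(=O)OC(C)(C)C)C[C@@H](C)C(=O)N(C)OC
F3 | step 15 | allyl-substituted enoate 3-methylbut-3-enyl ketone | CC(C)(C)[Si](C)(C)O[C@H](/C(CC=C)=C(\CO[Si](C)(C)C(C)(C)C)C(=O)OC(C)(C)C)C[C@@H](C)C(=O)CCC(C)=C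
F4 | step 15 | vinylogous aldol product, ring B cyclohexanol with C6 vinyl and C1 3-methylbut-3-enyl groups (C1/C6 mixture) | CC(C)(C)[Si](C)(C)O[C@H]1C[C@@H](C)C(O)(CCC(C)=C)C(C=C)/C1=C(/CO[Si](C)(C)C(C)(C)C)C(=O)OC(C)(C)C
F5 | step 15 | decalinol with C1–OH, C8–OTBS and C13–OTBS (C1/C6 mixture) | CC(C)(C)[Si](C)(C)O[C@H]1C[C@@H](C)C2(O)CCC(C)=CC2/C1=C(/CO[Si](C)(C)C(C)(C)C)C(=O)OC(C)(C)C
F0 | step 22 | none | none
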